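**Plan**

- Numbering: ring A is the phloroglucinol ring (C1 methyl; C2, C4 and C6 oxygen; C3 acyl; C5 side chain). Ring B is the tetramethyl enol-dione ring, joined through its C2' to the stereogenic CH.
- Cuts, in retrosynthetic order: the four O-benzyl masks; both bonds at the ketone carbon of the 3-phenylpropanoyl group (C3–CO and CO–CH2); the C3–I bond; the C5–CH bond; the CH=C2' bond of an alkylidene trione; the four C–CH3 bonds of ring B.
- Enabling feature: the acyl carbonyl carbon is bonded to ring A C3 on one side and to the CH2 of a 2-phenylethyl chain on the other. C3 lies between the oxygen-bearing C2 and C4 and is the only ring A carbon of the deacyl core that still carries hydrogen. C3 can therefore be iodinated without regiochemical choice, and the carbonyl carbon can enter as CO between that aryl iodide and the alkylborane made from styrene.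
- Forward order: ring B is made first from 2,4,6-trihydroxyacetophenone (dearomatising tetramethylation, deacetylation) and condensed with 3-phenylpropanal. Ring A is bought as 2-methylphloroglucinol and joined to it. Benzylation, iodination, three-component carbonylation and hydrogenolysis follow, and no ring forms after ring B.
- Stereochemistry: the single (R) centre arises in the conjugate Friedel–Crafts addition under a chiral aluminium lithium bis(binaphthoxide) catalyst. Capping the phenols and the enol then closes the retro-Michael channel until the last, neutral step.

Key step: step 8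

Assumption: one antipode of the BINOL-derived complex is taken to expose the face of the alkylidene trione that leads to the (R) adduct; that antipode is identified by a test reaction.

Step 1
Reactants: 1 2,4,6-trihydroxyacetophenone
Product: 2 2-acetyl-3-hydroxy-4,4,6,6-tetramethylcyclohex-2-ene-1,5-dione (acetylsyncarpic acid)
Conditions: MeI (6 equiv), NaOMe (5 equiv), MeOH, 0 °C → reflux; acidic work-up
Reagents that add atoms: iodomethane, CI
Why: Exhaustive dearomatising C-methylation of an acylphloroglucinol, in which the hydrogen-bonded phenoxides in methanol alkylate at carbon and each of the two free ring carbons takes up two methyl groups until the enolised tricarbonyl system can react no further.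

Step 2
Reactants: 2 acetylsyncarpic acid
Product: 3 2,2,4,4-tetramethylcyclohexane-1,3,5-trione (syncarpic acid)
Conditions: 6 M aq HCl, reflux
Reagents that add atoms: none
Why: Acid-mediated retro-Claisen deacylation, in which water adds to the exposed exocyclic acetyl carbonyl and acetic acid leaves, while the ring carbonyls are shielded by the gem-dimethyl groups.

Step 3
Reactants: 3 syncarpic acid; 4 3-phenylpropanal
Product: 6 2,2,4,4-tetramethyl-6-(3-phenylpropylidene)cyclohexane-1,3,5-trione, via piperidine Mannich base 5 (not isolated)
Conditions: piperidine (1.05 equiv), CH2Cl2, rt; then 1 M aq HCl, 0 °C, two-phase; used at once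
Reagents that add atoms: none
Why: Knoevenagel condensation run through the Mannich base, which holds the acceptor as its amine adduct so that a second molecule of 3 cannot add, after which acid-induced loss of piperidine frees the alkylidene trione, whose symmetric ring B leaves no E/Z question.

Step 4
Reactants: 6 alkylidene trione; 7 2-methylphloroglucinol (2-methylbenzene-1,3,5-triol)
Product: 8 3-hydroxy-4,4,6,6-tetramethyl-2-[(1R)-3-phenyl-1-(2,4,6-trihydroxy-3-methylphenyl)propyl]cyclohex-2-ene-1,5-dione (deacyl core)
Conditions: LiAl(BINOLate)2 (20 mol %, from LiAlH4 + 2 BINOL; the antipode that gives the (R) adduct), 7 (3 equiv), MS 4 Å, THF, −40 °C, slow addition of 6; pH 5 buffer, cold work-up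
Reagents that add atoms: none
Why: Catalytic asymmetric Friedel–Crafts-type Michael addition, a reaction type established for phloroglucinols and alkylidene syncarpic acids, in which aluminium binds a ring B carbonyl of 6 while a lithium binaphthoxide arm holds the phenoxide of 7, so that one of the two equivalent free ring A carbons attacks a single face of the exocyclic C=C inside the binaphthyl pocket and sets the (R) centre, with the excess of 7 and the slow addition of 6 holding back a second addition.

Step 5
Reactants: 8 deacyl core
Product: 9 3-(benzyloxy)-4,4,6,6-tetramethyl-2-{(1R)-3-phenyl-1-[2,4,6-tris(benzyloxy)-3-methylphenyl]propyl}cyclohex-2-ene-1,5-dione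
Conditions: BnBr (6 equiv), Cs2CO3 (6 equiv), DMF, 0 °C → rt
Reagents that add atoms: benzyl bromide, BrCc1ccccc1
Why: Fourfold Williamson O-alkylation in a polar aprotic solvent with a large counter-ion, which favours oxygen over carbon attack, and the stereocentre is safe because ring B is an enolate until it is capped and an enol ether afterwards, neither of which can depart as a carbanion in a retro-Michael step.

Step 6
Reactants: 9 tetrabenzyl ether
Product: 10 3-(benzyloxy)-2-{(1R)-1-[2,4,6-tris(benzyloxy)-3-iodo-5-methylphenyl]-3-phenylpropyl}-4,4,6,6-tetramethylcyclohex-2-ene-1,5-dione (tetra-O-benzyl iodide of the deacyl core)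
Conditions: NIS (1.1 equiv), DMF, 0 °C → rt, dark; enantiomeric purity checked on a chiral phase and raised by crystallisation if needed
Reagents that add atoms: N-iodosuccinimide, O=C1CCC(=O)N1I
Why: Electrophilic aromatic iodination of a 1,3,5-trialkoxyarene under acid-free conditions, which can only strike C3 because it is the sole ring A C–H and is activated by two ortho and one para benzyloxy groups, while the electron-poor enol ether and the plain phenyl rings do not compete.

Step 7
Reactants: 11 styrene
Product: 12 9-(2-phenylethyl)-9-borabicyclo[3.3.1]nonane
Conditions: 9-BBN-H (0.5 M in THF), styrene (1.05 equiv), 0 °C → rt; volatiles removed, residue taken up in THF under argon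
Reagents that add atoms: 9-borabicyclo[3.3.1]nonane, B1C2CCCC1CCC2
Why: Anti-Markovnikov hydroboration, in which the bulky dialkylborane places boron on the terminal carbon of styrene and the slight excess of alkene leaves no B–H bond that could reduce a carbonyl group later.

Step 8
Reactants: 10 tetra-O-benzyl iodide; 12 9-(2-phenylethyl)-9-borabicyclo[3.3.1]nonane; 13 carbon monoxide
Product: 14 3-(benzyloxy)-2-{(1R)-1-[2,4,6-tris(benzyloxy)-3-methyl-5-(3-phenylpropanoyl)phenyl]-3-phenylpropyl}-4,4,6,6-tetramethylcyclohex-2-ene-1,5-dione (tetra-O-benzyl ether of the target)
Conditions: Pd(PPh3)4 (10 mol %), K3PO4 (dry powder, 3 equiv), CO (5 bar), 12 (1.5 equiv), toluene–THF, 50 °C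
Reagents that add atoms: none
Why: Zerovalent palladium inserts into the C3–I bond of 10, CO binds and migrates to give the aroylpalladium iodide, the phosphate-activated borate of 12 hands over its primary 2-phenylethyl group, and reductive elimination from the acyl(alkyl)palladium releases 14, so the C3–C(=O) and C(=O)–CH2 bonds are made in one operation. The closest known reaction type is the carbonylative Suzuki–Miyaura coupling of iodoarenes with B-alkyl-9-borabicyclo[3.3.1]nonanes to alkyl aryl ketones. No ring closes and no stereocentre is created; the existing (R) centre is a spectator whose C–H is not acidic and whose retro-Michael escape is blocked because the three phenols and the enol are benzylated. The selectivity needed is carbonylative over direct coupling, and the two ortho benzyloxy groups secure it by shielding the arylpalladium species from the bulky borate but not from small CO, whose insertion moves the metal one atom away from the crowded ring before transmetalation has to occur. Loss of a beta-hydride is held back because the alkyl group reaches palladium only at the acyl stage, where reductive elimination is fast, and because the bicyclononyl cage transfers only the primary chain. Site selectivity is not in question, since 10 holds one carbon–iodine bond and its benzyl ethers, vinylogous ester and doubly neopentyl ring B ketone are inert to the catalyst and to K3PO4.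

Step 9
Reactants: 14 tetra-O-benzyl ether of the target
Product: 15 3-hydroxy-4,4,6,6-tetramethyl-2-{(1R)-3-phenyl-1-[2,4,6-trihydroxy-3-methyl-5-(3-phenylpropanoyl)phenyl]propyl}cyclohex-2-ene-1,5-dione (target, CNP0236721.1)
Conditions: H2 (1 atm), Pd/C (10 wt % Pd), EtOAc–EtOH, rt; filtration through Celite, no acid or base
Reagents that add atoms: none
Why: Catalytic hydrogenolysis cleaves the three aryl benzyl ethers and the vinylogous benzyl ester under neutral conditions, which spare the hydrogen-bonded aryl ketone, the tetrasubstituted enone and the all-carbon stereocentre and avoid both acid-induced cyclodehydration between ring A and ring B and base-induced retro-Michael scrambling.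

**Compound list**

1 | 2,4,6-trihydroxyacetophenone | CC(=O)c1c(O)cc(O)cc1O | starting material
2 | 2-acetyl-3-hydroxy-4,4,6,6-tetramethylcyclohex-2-ene-1,5-dione (acetylsyncarpic acid) | CC(=O)C1=C(O)C(C)(C)C(=O)C(C)(C)C1=O | intermediate
3 | 2,2,4,4-tetramethylcyclohexane-1,3,5-trione (syncarpic acid) | CC1(C)C(=O)CC(=O)C(C)(C)C1=O | intermediate
4 | 3-phenylpropanal | O=CCCc1ccccc1 | starting material
5 | 3-hydroxy-4,4,6,6-tetramethyl-2-[3-phenyl-1-(piperidin-1-yl)propyl]cyclohex-2-ene-1,5-dione (racemic Mannich base, not isolated) | O=C1C(C(CCc2ccccc2)N2CCCCC2)=C(O)C(C)(C)C(=O)C1(C)C | intermediate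
6 | 2,2,4,4-tetramethyl-6-(3-phenylpropylidene)cyclohexane-1,3,5-trione | O=C1C(=CCCc2ccccc2)C(=O)C(C)(C)C(=O)C1(C)C | intermediate
7 | 2-methylphloroglucinol | Cc1c(O)cc(O)cc1O | starting material
8 | (R)-deacyl core | Cc1c(O)cc(O)c([C@@H](CCc2ccccc2)C2=C(O)C(C)(C)C(=O)C(C)(C)C2=O)c1O | intermediate
9 | (R)-tetra-O-benzyl deacyl core | Cc1c(OCc2ccccc2)cc(OCc2ccccc2)c([C@@H](CCc2ccccc2)C2=C(OCc3ccccc3)C(C)(C)C(=O)C(C)(C)C2=O)c1OCc1ccccc1 | intermediate
10 | (R)-tetra-O-benzyl iodide of the deacyl core | Cc1c(OCc2ccccc2)c(I)c(OCc2ccccc2)c([C@@H](CCc2ccccc2)C2=C(OCc3ccccc3)C(C)(C)C(=O)C(C)(C)C2=O)c1OCc1ccccc1 | intermediate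
11 | styrene | C=Cc1ccccc1 | starting material
12 | 9-(2-phenylethyl)-9-borabicyclo[3.3.1]nonane | C1CCC2CCCC1B2CCc1ccccc1 | intermediate
13 | carbon monoxide | [C-]#[O+] | starting material
14 | (R)-tetra-O-benzyl ether of the target | Cc1c(OCc2ccccc2)c(C(=O)CCc2ccccc2)c(OCc2ccccc2)c([C@@H](CCc2ccccc2)C2=C(OCc3ccccc3)C(C)(C)C(=O)C(C)(C)C2=O)c1OCc1ccccc1 | intermediate
15 | CNP0236721.1, (R) | Cc1c(O)c(C(=O)CCc2ccccc2)c(O)c([C@@H](CCc2ccccc2)C2=C(O)C(C)(C)C(=O)C(C)(C)C2=O)c1O | target

Total step count: 9.
Longest linear sequence: 8 steps (1 → 2 → 3 → 6 → 8 → 9 → 10 → 14 → 15). Step 7 is a one-step side branch.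

**Steps most likely to fail**

1. Step 4.
   - What may go wrong: an uncatalysed background addition could erode facial selectivity. The acidic enol being formed could protonate the basic catalyst, with the same effect. Ring A could also be alkylated twice.
   - Fallback (resolution in place of asymmetric catalysis): setting out from 6 and 7, the addition is run without chiral control (Et3N, THF, 0 °C) to give the racemic deacyl core F1. This is benzylated as in step 5 to the racemic tetrabenzyl ether F2, which has no free phenol or enol and cannot racemise. Preparative chromatography on a chiral stationary phase (amylose tris(3,5-dimethylphenylcarbamate), supercritical CO2–MeOH) then divides it into 9 and the (S)-tetrabenzyl ether F3. The route is rejoined at 9.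

2. Step 8.
   - What may go wrong: alkyl transfer from the bulky borate to the crowded aroylpalladium species could be sluggish. That would leave room for coupling without CO uptake, for protodeiodination and for hydrolysis of the acyl complex.
   - Fallback (CO is kept as the carbonyl carbon, but the partner changes to an sp carbon and the chain is saturated later): setting out from 10, a carbonylative Sonogashira coupling with phenylacetylene (PdCl2(PPh3)2, Et3N, CO 5 bar, toluene, 60 °C) uses a slim nucleophile without beta-hydrogen and should give the tetra-O-benzyl alkynone F4. Hydrogen over Pd/C saturates the triple bond faster than it cleaves benzyl ethers, so a free ortho-hydroxy alkynone that could cyclise is never present. The same operation then removes the four benzyl groups. The route is rejoined at 15.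

3. Step 5.
   - What may go wrong: alkylation could occur at carbon instead of oxygen at the free ring A position. Capping of the crowded ring B enolate could also stay incomplete.
   - Fallback (ester relay in place of direct alkylation of the polyphenoxide): setting out from 8, Ac2O–pyridine at 0 °C gives the tetraacetate F5. BnCl, NaH and a measured amount of water in DMF (0 °C → rt) then cleave the esters one after another, and each oxygen anion is benzylated as it is freed. Ring A is thus never a polyphenoxide, the species prone to carbon attack. The labile enol acetate is opened first and meets the full excess of benzyl chloride. The route is rejoined at 9.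

**Further compounds**

F1 | step 4 | racemic deacyl core | Cc1c(O)cc(O)c(C(CCc2ccccc2)C2=C(O)C(C)(C)C(=O)C(C)(C)C2=O)c1O
F2 | step 4 | racemic tetrabenzyl ether | Cc1c(OCc2ccccc2)cc(OCc2ccccc2)c(C(CCc2ccccc2)C2=C(OCc3ccccc3)C(C)(C)C(=O)C(C)(C)C2=O)c1OCc1ccccc1
F3 | step 4 | (S)-tetrabenzyl ether | Cc1c(OCc2ccccc2)cc(OCc2ccccc2)c([C@H](CCc2ccccc2)C2=C(OCc3ccccc3)C(C)(C)C(=O)C(C)(C)C2=O)c1OCc1ccccc1
F4 | step 8 | (R)-tetra-O-benzyl alkynone | Cc1c(OCc2ccccc2)c(C(=O)C#Cc2ccccc2)c(OCc2ccccc2)c([C@@H](CCc2ccccc2)C2=C(OCc3ccccc3)C(C)(C)C(=O)C(C)(C)C2=O)c1OCc1ccccc1
F5 | step 5 | (R)-tetraacetate of the deacyl core | Cc1c(OC(C)=O)cc(OC(C)=O)c([C@@H](CCc2ccccc2)C2=C(OC(C)=O)C(C)(C)C(=O)C(C)(C)C2=O)c1OC(C)=O
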